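**Plan**

Numbering: ring carbons C1 (carboxyl-bearing) to C14 as in the systematic name, side chain C1′–C7′. The retrosynthesis cuts, in this order: the ring bond C4–C5 (ring closure), the C5=C6 olefin, the ring bond C14–C1, the C7–C8 bond together with the 2′E olefin (Claisen), and the C3′–C4′ bond.
Enabling feature: C4 is the far end of the homoallylic unit C1=C2–C3–C4 of the 14-membered ring, so it can be made a primary B-alkyl carbon by hydroboration of a C1=C2–C3=C4 diene. C5 is the methyl-bearing sp2 carbon of the only Z olefin (C5=C6), so its geometry can be fixed in the open chain as a (Z)-alkenyl iodide and carried through a stereoretentive palladium coupling.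
Forward: geranyl acetate (C8–C13, 11-Me, C1′–C3′) is oxidized at C3′, allylated and prenyl-capped (C4′–C7′), then rearranged (Johnson–Claisen; brings C7 and C6). C13 becomes a diene (adds C14), which is hydroborated and coupled to a 2-bromodiene linchpin (C1–C4 plus the carboxyl carbon). C6 becomes the (Z)-iodoalkene (C5, 5-Me), a second hydroboration/Suzuki–Miyaura coupling closes the ring at C4–C5, and CH2OSi is oxidized to CO2H.
Stereochemistry: C8 (R) comes from 1,3-chirality transfer in the chair Claisen from an (R)-carbinol set by Brown allylboration. 2′E comes from the same chair, 11E from geraniol, 1E from a halo-ylide Wittig plus retentive coupling, and 5Z from an iodo-ylide Wittig plus retentive coupling.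

Key step: step 14

**Route**

Step 1
Reactants: 1 acrolein
Product: 2 ethyl (2Z)-2-bromopenta-2,4-dienoate
Conditions: Ph3P=CHCO2Et, NBS, CH2Cl2, −20 °C; then 1, K2CO3, −20 °C → rt
Reagents that add atoms: ethyl (triphenylphosphoranylidene)acetate CCOC(=O)C=P(c1ccccc1)(c1ccccc1)c1ccccc1; N-bromosuccinimide O=C1CCC(=O)N1Br
Why: Bromination of the stabilized ylide in the flask gives Ph3P=C(Br)CO2Et, whose Wittig reaction should place the ester trans to the vinyl group as stabilized ylides do, giving the (2Z)-bromodienoate (halo-ylide Wittig olefination).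

Step 2
Reactants: 2 ethyl (2Z)-2-bromopenta-2,4-dienoate
Product: 3 (2Z)-2-bromopenta-2,4-dien-1-ol
Conditions: i-Bu2AlH (2.3 equiv), CH2Cl2, −78 °C; aq. KNaC4H4O6 work-up
Reagents that add atoms: none
Why: i-Bu2AlH should reduce the conjugated ester 1,2 to the allylic alcohol at low temperature without touching the alkenyl bromide or the diene (ester reduction).

Step 3
Reactants: 3 (2Z)-2-bromopenta-2,4-dien-1-ol
Product: 4 {[(2Z)-2-bromopenta-2,4-dien-1-yl]oxy}(tert-butyl)dimethylsilane
Conditions: t-BuMe2SiCl, imidazole, CH2Cl2, 0 °C → rt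
Reagents that add atoms: tert-butyldimethylsilyl chloride CC(C)(C)[Si](C)(C)Cl
Why: Silylation of the primary alcohol masks the future carboxyl carbon as a group inert to boranes, i-Bu2AlH and ylides (silyl ether protection).

Step 4
Reactants: 5 geranyl acetate
Product: 7 (2E,6E)-3,7-dimethyl-8-oxoocta-2,6-dien-1-yl acetate, via allylic alcohol 6 (not isolated)
Conditions: SeO2 (cat.), t-BuOOH, salicylic acid (cat.), CH2Cl2, rt; crude mixture, MnO2, CH2Cl2, rt
Reagents that add atoms: tert-butyl hydroperoxide CC(C)(C)OO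
Why: SeO2-catalysed allylic oxidation (ene reaction then [2,3]-shift) should attack the (E)-methyl of the electron-rich terminal olefin, the 2,3-olefin being deactivated by the allylic acetate, and MnO2 converges the alcohol/aldehyde mixture on the (E)-enal (Riley allylic oxidation, then allylic alcohol oxidation).

Step 5
Reactants: 7 (2E,6E)-3,7-dimethyl-8-oxoocta-2,6-dien-1-yl acetate
Product: 8 (2E,6E,8R)-8-hydroxy-3,7-dimethylundeca-2,6,10-trien-1-yl acetate
Conditions: B-allyldiisopinocampheylborane made from (−)-α-pinene (lIpc2B(allyl), 1 M in pentane), Et2O, −78 °C; then NaBO3·4H2O, THF/H2O, rt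
Reagents that add atoms: B-allyldiisopinocampheylborane from (−)-α-pinene C=CCB([C@H]1C[C@H]2C[C@@H]([C@@H]1C)C2(C)C)[C@H]1C[C@H]2C[C@@H]([C@@H]1C)C2(C)C
Why: Brown allylboration through a chair six-membered transition state in which the isopinocampheyl groups of the (−)-α-pinene-derived reagent should direct allyl to the Re face of the 2-methyl-2-enal (the antipodal reagent gives (S)-carbinols from 2-alkenyl and aryl aldehydes), setting the (8R)-carbinol; perborate work-up spares the acetate.

Step 6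
Reactants: 8 (2E,6E,8R)-8-hydroxy-3,7-dimethylundeca-2,6,10-trien-1-yl acetate
Product: 9 (2E,6E,8R)-8-hydroxy-3,7,11-trimethyldodeca-2,6,10-trien-1-yl acetate
Conditions: second-generation Grubbs catalyst RuCl2(=CHPh)(PCy3)(H2IMes) (5 mol %), 2-methylbut-2-ene/CH2Cl2, 40 °C
Reagents that add atoms: 2-methylbut-2-ene CC=C(C)C
Why: Olefin cross-metathesis of the only monosubstituted olefin with excess 2-methylbut-2-ene should cap it as the isopropylidene (prenyl) terminus, the trisubstituted olefins being inert to the ruthenium carbene.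

Step 7
Reactants: 9 (2E,6E,8R)-8-hydroxy-3,7,11-trimethyldodeca-2,6,10-trien-1-yl acetate
Product: 11 methyl (3R,4E)-3-[(3E)-5-acetoxy-3-methylpent-3-en-1-yl]-4,8-dimethylnona-4,7-dienoate, via ketene acetal 10 (not isolated)
Conditions: MeC(OMe)3 (excess), EtCO2H (cat.), xylene, 135 °C, MeOH distilled off
Reagents that add atoms: trimethyl orthoacetate CC(OC)(OC)OC
Why: Johnson orthoester Claisen rearrangement, in which the ketene acetal should rearrange through a chair with the prenyl CH2 equatorial, so that the new olefin is (E) and the C–O chirality is passed suprafacially to the new C–C bond, giving the (3R) centre (ring C8) together with C7 and the C6 ester.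

Step 8
Reactants: 11 methyl (3R,4E)-3-[(3E)-5-acetoxy-3-methylpent-3-en-1-yl]-4,8-dimethylnona-4,7-dienoate
Product: 12 methyl (3R,4E)-3-[(3E)-5-hydroxy-3-methylpent-3-en-1-yl]-4,8-dimethylnona-4,7-dienoate
Conditions: K2CO3 (cat.), MeOH, 0 °C → rt
Reagents that add atoms: none
Why: Methanolysis should remove the allylic acetate, exchange at the methyl ester being degenerate (transesterification).

Step 9
Reactants: 12 methyl (3R,4E)-3-[(3E)-5-hydroxy-3-methylpent-3-en-1-yl]-4,8-dimethylnona-4,7-dienoate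
Product: 13 methyl (3R,4E)-4,8-dimethyl-3-[(3E)-3-methyl-5-oxopent-3-en-1-yl]nona-4,7-dienoate
Conditions: MnO2, CH2Cl2, rt
Reagents that add atoms: none
Why: MnO2 should oxidize only the allylic alcohol and keep the (E)-geometry of the resulting enal (allylic oxidation).

Step 10
Reactants: 13 methyl (3R,4E)-4,8-dimethyl-3-[(3E)-3-methyl-5-oxopent-3-en-1-yl]nona-4,7-dienoate
Product: 14 methyl (3R,4E)-4,8-dimethyl-3-[(3E)-3-methylhexa-3,5-dien-1-yl]nona-4,7-dienoate
Conditions: Ph3PCH3Br, NaN(SiMe3)2, THF, −78 → 0 °C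
Reagents that add atoms: methyltriphenylphosphonium bromide C[P+](c1ccccc1)(c1ccccc1)c1ccccc1.[Br-]
Why: Wittig methylenation of the enal is much faster than attack on the ester and should give the terminal 1,3-diene (new carbon = ring C14) with the (E)-trisubstituted olefin unchanged.

Step 11
Reactants: 14 methyl (3R,4E)-4,8-dimethyl-3-[(3E)-3-methylhexa-3,5-dien-1-yl]nona-4,7-dienoate; 4 {[(2Z)-2-bromopenta-2,4-dien-1-yl]oxy}(tert-butyl)dimethylsilane
Product: 16 methyl (3R,4E)-3-[(3E,7E)-7-({[tert-butyl(dimethyl)silyl]oxy}methyl)-3-methyldeca-3,7,9-trien-1-yl]-4,8-dimethylnona-4,7-dienoate, via B-alkyl borane 15 (not isolated)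
Conditions: 9-BBN-H dimer (1.05 equiv B–H), THF, 0 °C → rt; then 4, Pd(dppf)Cl2 (5 mol %), AsPh3, aq. K3PO4, DMF, rt
Reagents that add atoms: none
Why: 9-BBN-H should hydroborate only the monosubstituted terminus of the 1,3-diene to a primary homoallylic borane, which undergoes B-alkyl Suzuki–Miyaura coupling with the alkenyl bromide with retention, so that the CH2OSi group ends trans to the vinyl group (future 1E) and the C14–C1 bond is made.

Step 12
Reactants: 16 methyl (3R,4E)-3-[(3E,7E)-7-({[tert-butyl(dimethyl)silyl]oxy}methyl)-3-methyldeca-3,7,9-trien-1-yl]-4,8-dimethylnona-4,7-dienoate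
Product: 17 (3R,4E)-3-[(3E,7E)-7-({[tert-butyl(dimethyl)silyl]oxy}methyl)-3-methyldeca-3,7,9-trien-1-yl]-4,8-dimethylnona-4,7-dienal
Conditions: i-Bu2AlH (1.1 equiv), CH2Cl2, −78 °C; aq. KNaC4H4O6 work-up
Reagents that add atoms: none
Why: At −78 °C the reduction should stop at the aluminium hemiacetal, which gives the aldehyde on work-up; the stereocentre is β to the carbonyl and cannot epimerize (partial ester reduction).

Step 13
Reactants: 17 (3R,4E)-3-[(3E,7E)-7-({[tert-butyl(dimethyl)silyl]oxy}methyl)-3-methyldeca-3,7,9-trien-1-yl]-4,8-dimethylnona-4,7-dienal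
Product: 18 (3E,7E,11R,13Z)-4-({[tert-butyl(dimethyl)silyl]oxy}methyl)-14-iodo-8-methyl-11-[(2E)-6-methylhepta-2,5-dien-2-yl]pentadeca-1,3,7,13-tetraene
Conditions: EtPPh3I, n-BuLi, THF, rt; I2, −78 °C; NaN(SiMe3)2, −20 °C; then 17, −78 → −20 °C
Reagents that add atoms: ethyltriphenylphosphonium iodide CC[P+](c1ccccc1)(c1ccccc1)c1ccccc1.[I-]; iodine II
Why: Stork–Zhao-type Wittig olefination with the α-iodo ylide Ph3P=C(I)CH3 should give the 2-iodo-2-alkene with iodine cis to the chain under kinetic control, fixing the future 5Z geometry in the open chain.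

Step 14
Reactants: 18 (3E,7E,11R,13Z)-4-({[tert-butyl(dimethyl)silyl]oxy}methyl)-14-iodo-8-methyl-11-[(2E)-6-methylhepta-2,5-dien-2-yl]pentadeca-1,3,7,13-tetraene
Product: 20 tert-butyl{[(1E,5Z,8R,11E)-5,11-dimethyl-8-[(2E)-6-methylhepta-2,5-dien-2-yl]cyclotetradeca-1,5,11-trien-1-yl]methoxy}dimethylsilane, via B-alkyl borane 19 (not isolated)
Conditions: 9-BBN-H dimer (1.2 equiv B–H), THF, 0 °C → rt; then syringe-pump addition to Pd(dppf)Cl2 (20 mol %), AsPh3, Cs2CO3, DMF/THF/H2O, 50 °C, final 2 mM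
Reagents that add atoms: none
Why: 9-BBN-H should add only to the monosubstituted terminus of the 1,3-diene (boron on C4), and the borane 19 is fed slowly to the catalyst so that oxidative addition of zerovalent palladium into the C5–I bond, base-assisted transfer of the primary alkyl group from boron to palladium and reductive elimination form the C4–C5 bond. The closest known reaction type is the B-alkyl Suzuki–Miyaura macrocyclization of ω-boryl alkenyl iodides used for macrocyclic terpenoids and macrolides. The 14-membered carbocycle is closed end to end by intramolecular alkenyl–alkyl cross-coupling, that is by reductive elimination from a 15-membered palladacycle under pseudo-high dilution, not by attack on a π bond. No new stereocentre arises: C8 is remote and untouched, and the 5Z geometry should be carried over from the (Z)-iodide because oxidative addition and reductive elimination both retain configuration at the alkenyl carbon. The step needs chemoselective hydroboration (secured by the steric bias of 9-BBN-H for the only monosubstituted C=C over the trisubstituted olefins and the iodoalkene), ring closure over oligomerization (slow addition, low concentration) and coupling faster than β-hydride elimination (dppf/AsPh3 ligand set). The cis placing of C7 and the C–I bond on the olefin turns the chain back on itself, which should ease closure.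

Step 15
Reactants: 20 tert-butyl{[(1E,5Z,8R,11E)-5,11-dimethyl-8-[(2E)-6-methylhepta-2,5-dien-2-yl]cyclotetradeca-1,5,11-trien-1-yl]methoxy}dimethylsilane
Product: 21 [(1E,5Z,8R,11E)-5,11-dimethyl-8-[(2E)-6-methylhepta-2,5-dien-2-yl]cyclotetradeca-1,5,11-trien-1-yl]methanol
Conditions: Bu4NF, THF, 0 °C → rt
Reagents that add atoms: none
Why: Fluoride should cleave the Si–O bond and free the allylic alcohol without affecting the olefins (desilylation).

Step 16
Reactants: 21 [(1E,5Z,8R,11E)-5,11-dimethyl-8-[(2E)-6-methylhepta-2,5-dien-2-yl]cyclotetradeca-1,5,11-trien-1-yl]methanol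
Product: 23 (1E,5Z,8R,11E)-5,11-dimethyl-8-[(2E)-6-methylhepta-2,5-dien-2-yl]cyclotetradeca-1,5,11-triene-1-carboxylic acid, via enal 22 (not isolated)
Conditions: MnO2, CH2Cl2, rt; filter; then NaClO2, NaH2PO4, 2-methylbut-2-ene, t-BuOH/H2O, 0 °C → rt
Reagents that add atoms: sodium chlorite [Na+].[O-]Cl=O
Why: MnO2 should oxidize the allylic alcohol to the (E)-enal and the Pinnick chlorite oxidation should take it to the acid, excess 2-methylbut-2-ene trapping HOCl so that the five olefins and their geometry are kept.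

**Compound list**

1 | acrolein | C=CC=O | starting material
2 | ethyl (2Z)-2-bromopenta-2,4-dienoate | C=C/C=C(\Br)C(=O)OCC | intermediate
3 | (2Z)-2-bromopenta-2,4-dien-1-ol | C=C/C=C(\Br)CO | intermediate
4 | {[(2Z)-2-bromopenta-2,4-dien-1-yl]oxy}(tert-butyl)dimethylsilane | C=C/C=C(\Br)CO[Si](C)(C)C(C)(C)C | intermediate
5 | geranyl acetate, (2E)-3,7-dimethylocta-2,6-dien-1-yl acetate | CC(C)=CCC/C(C)=C/COC(C)=O | starting material
6 | (2E,6E)-8-hydroxy-3,7-dimethylocta-2,6-dien-1-yl acetate | OC/C(C)=C/CC/C(C)=C/COC(C)=O | intermediate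
7 | (2E,6E)-3,7-dimethyl-8-oxoocta-2,6-dien-1-yl acetate | O=C/C(C)=C/CC/C(C)=C/COC(C)=O | intermediate
8 | (2E,6E,8R)-8-hydroxy-3,7-dimethylundeca-2,6,10-trien-1-yl acetate | C=CC[C@@H](O)/C(C)=C/CC/C(C)=C/COC(C)=O | intermediate
9 | (2E,6E,8R)-8-hydroxy-3,7,11-trimethyldodeca-2,6,10-trien-1-yl acetate | CC(C)=CC[C@@H](O)/C(C)=C/CC/C(C)=C/COC(C)=O | intermediate
10 | (2E,6E,8R)-8-[(1-methoxyethenyl)oxy]-3,7,11-trimethyldodeca-2,6,10-trien-1-yl acetate (ketene acetal) | CC(C)=CC[C@@H](OC(=C)OC)/C(C)=C/CC/C(C)=C/COC(C)=O | intermediate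
11 | methyl (3R,4E)-3-[(3E)-5-acetoxy-3-methylpent-3-en-1-yl]-4,8-dimethylnona-4,7-dienoate | COC(=O)C[C@@H](CC/C(C)=C/COC(C)=O)/C(C)=C/CC=C(C)C | intermediate
12 | methyl (3R,4E)-3-[(3E)-5-hydroxy-3-methylpent-3-en-1-yl]-4,8-dimethylnona-4,7-dienoate | COC(=O)C[C@@H](CC/C(C)=C/CO)/C(C)=C/CC=C(C)C | intermediate
13 | methyl (3R,4E)-4,8-dimethyl-3-[(3E)-3-methyl-5-oxopent-3-en-1-yl]nona-4,7-dienoate | COC(=O)C[C@@H](CC/C(C)=C/C=O)/C(C)=C/CC=C(C)C | intermediate
14 | methyl (3R,4E)-4,8-dimethyl-3-[(3E)-3-methylhexa-3,5-dien-1-yl]nona-4,7-dienoate | COC(=O)C[C@@H](CC/C(C)=C/C=C)/C(C)=C/CC=C(C)C | intermediate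
15 | methyl (3R,4E)-3-[(3E)-6-(9-borabicyclo[3.3.1]nonan-9-yl)-3-methylhex-3-en-1-yl]-4,8-dimethylnona-4,7-dienoate | COC(=O)C[C@@H](CC/C(C)=C/CCB1C2CCCC1CCC2)/C(C)=C/CC=C(C)C | intermediate
16 | methyl (3R,4E)-3-[(3E,7E)-7-({[tert-butyl(dimethyl)silyl]oxy}methyl)-3-methyldeca-3,7,9-trien-1-yl]-4,8-dimethylnona-4,7-dienoate | COC(=O)C[C@@H](CC/C(C)=C/CC/C(CO[Si](C)(C)C(C)(C)C)=C\C=C)/C(C)=C/CC=C(C)C | intermediate
17 | (3R,4E)-3-[(3E,7E)-7-({[tert-butyl(dimethyl)silyl]oxy}methyl)-3-methyldeca-3,7,9-trien-1-yl]-4,8-dimethylnona-4,7-dienal | O=CC[C@@H](CC/C(C)=C/CC/C(CO[Si](C)(C)C(C)(C)C)=C\C=C)/C(C)=C/CC=C(C)C | intermediate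
18 | (3E,7E,11R,13Z)-4-({[tert-butyl(dimethyl)silyl]oxy}methyl)-14-iodo-8-methyl-11-[(2E)-6-methylhepta-2,5-dien-2-yl]pentadeca-1,3,7,13-tetraene | C/C(I)=C/C[C@@H](CC/C(C)=C/CC/C(CO[Si](C)(C)C(C)(C)C)=C\C=C)/C(C)=C/CC=C(C)C | intermediate
19 | (3E,7E,11R,13Z)-1-(9-borabicyclo[3.3.1]nonan-9-yl)-4-({[tert-butyl(dimethyl)silyl]oxy}methyl)-14-iodo-8-methyl-11-[(2E)-6-methylhepta-2,5-dien-2-yl]pentadeca-3,7,13-triene | C/C(I)=C/C[C@@H](CC/C(C)=C/CC/C(CO[Si](C)(C)C(C)(C)C)=C\CCB1C2CCCC1CCC2)/C(C)=C/CC=C(C)C | intermediate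
20 | tert-butyl{[(1E,5Z,8R,11E)-5,11-dimethyl-8-[(2E)-6-methylhepta-2,5-dien-2-yl]cyclotetradeca-1,5,11-trien-1-yl]methoxy}dimethylsilane | CC(C)=CC/C=C(\C)[C@H]1C/C=C(/C)CC/C=C(/CO[Si](C)(C)C(C)(C)C)CC/C=C(\C)CC1 | intermediate
21 | [(1E,5Z,8R,11E)-5,11-dimethyl-8-[(2E)-6-methylhepta-2,5-dien-2-yl]cyclotetradeca-1,5,11-trien-1-yl]methanol | CC(C)=CC/C=C(\C)[C@H]1C/C=C(/C)CC/C=C(/CO)CC/C=C(\C)CC1 | intermediate
22 | (1E,5Z,8R,11E)-5,11-dimethyl-8-[(2E)-6-methylhepta-2,5-dien-2-yl]cyclotetradeca-1,5,11-triene-1-carbaldehyde | CC(C)=CC/C=C(\C)[C@H]1C/C=C(/C)CC/C=C(/C=O)CC/C=C(\C)CC1 | intermediate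
23 | (1E,5Z,8R,11E)-5,11-dimethyl-8-[(2E)-6-methylhepta-2,5-dien-2-yl]cyclotetradeca-1,5,11-triene-1-carboxylic acid | CC(C)=CC/C=C(\C)[C@H]1C/C=C(/C)CC/C=C(/C(=O)O)CC/C=C(\C)CC1 | target

**Step count and risks**

Total step count: 16. Longest linear sequence: 13 steps (steps 4–16 from geranyl acetate); the linchpin branch (steps 1–3) joins at step 11.

Steps most likely to fail:

1. Step 14 (ring closure). What may go wrong: intermolecular coupling to oligomers, protodeboronation of the borane, or β-hydride elimination of the alkylpalladium before reductive elimination. Fallback: the route sets out again from 18. Borane 19 would be oxidized (NaBO3·4H2O) to the primary alcohol F1, which I2/PPh3/imidazole would convert into the primary iodide F2. Zinc dust with LiCl in THF should insert only into the C(sp3)–I bond to give the alkylzinc iodide F3, which would be cyclized by an intramolecular Negishi coupling (Pd2(dba)3, P(2-furyl)3, THF/NMP, slow addition) under base-free, water-free conditions. This gives 20, where the route is rejoined.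

2. Step 13 (iodo-olefination). What may go wrong: decay of the α-iodo ylide before it meets the aldehyde, loss of iodine to the plain ethylidene olefin, and erosion of the Z-selectivity. Fallback: the route sets out from aldehyde 17. PPh3/CCl4 would give the 1,1-dichloroalkene F4. A trans-selective Negishi monomethylation (MeZnCl, Pd(DPEphos)Cl2, DMF) should replace only the chlorine trans to the chain and give the (Z)-2-chloroalkene F5, with chlorine cis to the chain. Hydroboration with 9-BBN-H would give the borane F6, and B-alkyl Suzuki–Miyaura closure at the C–Cl bond (Pd(OAc)2, SPhos, K3PO4, THF/H2O, slow addition) returns to the route at 20.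

3. Step 11 (fragment coupling). What may go wrong: slow transfer of the alkyl group from boron under aqueous base, so that polymerization of the bromodiene, β-hydride elimination and ester hydrolysis compete. Fallback: the route sets out from diene 14. Hydroboration and oxidation (9-BBN-H; NaBO3·4H2O) would give the homoallylic alcohol F7, and I2/PPh3/imidazole the homoallylic iodide F8. A nickel-catalysed reductive cross-electrophile coupling of F8 with bromide 4 (NiI2, 4,4′-di-tert-butyl-2,2′-bipyridine, Zn powder, N,N-dimethylacetamide, rt) should join the two halides with retention at the alkenyl carbon and return to the route at 16.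

**Further compounds**

F1 | step 14 | (3E,7E,11R,13Z)-4-({[tert-butyl(dimethyl)silyl]oxy}methyl)-14-iodo-8-methyl-11-[(2E)-6-methylhepta-2,5-dien-2-yl]pentadeca-3,7,13-trien-1-ol | C/C(I)=C/C[C@@H](CC/C(C)=C/CC/C(CO[Si](C)(C)C(C)(C)C)=C\CCO)/C(C)=C/CC=C(C)C
F2 | step 14 | (3E,7E,11R,13Z)-4-({[tert-butyl(dimethyl)silyl]oxy}methyl)-1,14-diiodo-8-methyl-11-[(2E)-6-methylhepta-2,5-dien-2-yl]pentadeca-3,7,13-triene | C/C(I)=C/C[C@@H](CC/C(C)=C/CC/C(CO[Si](C)(C)C(C)(C)C)=C\CCI)/C(C)=C/CC=C(C)C
F3 | step 14 | alkylzinc iodide of F2 (C1–ZnI of the pentadecatriene chain, ring C4) | C/C(I)=C/C[C@@H](CC/C(C)=C/CC/C(CO[Si](C)(C)C(C)(C)C)=C\CC[Zn]I)/C(C)=C/CC=C(C)C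
F4 | step 13 | (3E,7E,11R)-4-({[tert-butyl(dimethyl)silyl]oxy}methyl)-14,14-dichloro-8-methyl-11-[(2E)-6-methylhepta-2,5-dien-2-yl]tetradeca-1,3,7,13-tetraene | ClC(Cl)=CC[C@@H](CC/C(C)=C/CC/C(CO[Si](C)(C)C(C)(C)C)=C\C=C)/C(C)=C/CC=C(C)C
F5 | step 13 | (3E,7E,11R,13Z)-4-({[tert-butyl(dimethyl)silyl]oxy}methyl)-14-chloro-8-methyl-11-[(2E)-6-methylhepta-2,5-dien-2-yl]pentadeca-1,3,7,13-tetraene | C/C(Cl)=C/C[C@@H](CC/C(C)=C/CC/C(CO[Si](C)(C)C(C)(C)C)=C\C=C)/C(C)=C/CC=C(C)C
F6 | step 13 | (3E,7E,11R,13Z)-1-(9-borabicyclo[3.3.1]nonan-9-yl)-4-({[tert-butyl(dimethyl)silyl]oxy}methyl)-14-chloro-8-methyl-11-[(2E)-6-methylhepta-2,5-dien-2-yl]pentadeca-3,7,13-triene | C/C(Cl)=C/C[C@@H](CC/C(C)=C/CC/C(CO[Si](C)(C)C(C)(C)C)=C\CCB1C2CCCC1CCC2)/C(C)=C/CC=C(C)C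
F7 | step 11 | methyl (3R,4E)-3-[(3E)-6-hydroxy-3-methylhex-3-en-1-yl]-4,8-dimethylnona-4,7-dienoate | COC(=O)C[C@@H](CC/C(C)=C/CCO)/C(C)=C/CC=C(C)C
F8 | step 11 | methyl (3R,4E)-3-[(3E)-6-iodo-3-methylhex-3-en-1-yl]-4,8-dimethylnona-4,7-dienoate | COC(=O)C[C@@H](CC/C(C)=C/CCI)/C(C)=C/CC=C(C)C
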